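## Retrosynthetic overview

1. The target is opened at the lactone C–O bond and at C1–C2 to give an acyclic, achiral bromo-enal ester. Divalent chromium reverses the polarity of the β-carbon of its 2-(bromomethyl)enoate, making it a homoenolate (d3) equivalent that attacks the enal carbonyl carbon C2.
2. Ring order: the 14-membered carbocycle closes first and the γ-lactone closes directly after it, in the same final flask. Both stereocentres are set there by a chiral ligand on chromium.
3. The bromo-enal ester comes from cross-metathesis of a terminal alkene with methyl 2-(bromomethyl)acrylate, after MnO2 oxidation of the C2 alcohol.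
4. The C6–C7 bond comes from a B-alkyl Suzuki coupling of hydroborated (E)-3-methylpenta-2,4-dien-1-ol with a Z-vinyl iodide.
5. The Z-vinyl iodide (C7=C8 bearing CH2OAc) comes from anti-carbomagnesiation of propargyl alcohol with a homoallylic Grignard reagent. That reagent comes from hex-1-en-5-yne by methylalumination and oxirane opening.

Assumption: cembrane numbering is used (C1 = ring CH bearing C15, C2 = CH–O, C19 = acetoxymethyl carbon on C8); the SMILES decodes to the cis-fused (1S,2S)-lactone with 3E, 7Z (chain-trans) and 11E alkenes; both enantiomers of the ligand are equally available, and the route is written for the one that proves to give Re-face attack at C2.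

## Route

Step 1
Reactants: 1 hex-1-en-5-yne; 2 trimethylaluminium; 3 oxirane
Product: 6 (3E)-4-methylocta-3,7-dien-1-ol, via alkenylalane 4 (not isolated), via lithium alanate 5 (not isolated)
Conditions: Me3Al (2 equiv), Cp2ZrCl2 (25 mol %), CH2Cl2, 0 °C to rt; evaporate, hexane; n-BuLi (1 equiv), THF, −78 °C; oxirane (3 equiv), −78 °C to rt; aqueous work-up
Reagents that add atoms: trimethylaluminium 2, C[Al](C)C; oxirane 3, C1CO1; n-butyllithium, [Li]CCCC (stays only in 5)
Why: Negishi zirconium-catalysed methylalumination adds Me and Al syn and regioselectively across the terminal alkyne (the monosubstituted alkene reacts far more slowly), which fixes the E-trisubstituted C11=C12 alkene, and the derived alanate opens oxirane with retention of alkene geometry.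

Step 2
Reactants: 6 (3E)-4-methylocta-3,7-dien-1-ol
Product: 7 (5E)-8-bromo-5-methylocta-1,5-diene
Conditions: CBr4, PPh3, CH2Cl2, 0 °C
Reagents that add atoms: tetrabromomethane, BrC(Br)(Br)Br
Why: The Appel reaction displaces the oxyphosphonium salt of a primary alcohol by SN2 under neutral conditions that leave both alkenes untouched.

Step 3
Reactants: 7 (5E)-8-bromo-5-methylocta-1,5-diene; 8 prop-2-yn-1-ol; 9 acetic anhydride
Product: 14 (2Z,5E)-2-(iodomethylidene)-6-methyldeca-5,9-dien-1-yl acetate, via Grignard reagent 10 (not isolated), via magnesium propynolate 11 (not isolated), via vinylmagnesium chelate 12 (not isolated), via iodo alkoxide 13 (not isolated)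
Conditions: (a) 7, Mg, THF, rt; (b) 8, EtMgBr (1.0 equiv), THF, −20 °C; (c) a + b, CuI (15 mol %), −10 °C to rt; (d) I2, −78 to 0 °C; (e) Ac2O, DMAP (cat.), 0 °C to rt
Reagents that add atoms: magnesium, [Mg] (stays only in 10 and 12); ethylmagnesium bromide, CC[Mg]Br (MgBr stays only in 11 to 13); iodine, [I][I]; acetic anhydride 9, CC(=O)OC(C)=O
Why: Copper-catalysed, alkoxide-directed anti-carbomagnesiation of the propargylic alkoxide puts the alkyl group on the carbon next to CH2O and the magnesium on the terminal carbon, cis to CH2O in a five-membered chelate, so iodinolysis with retention gives only the Z-iodoalkene (the geometry needed at C7=C8), and the remaining magnesium alkoxide is acetylated in the same flask.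

Step 4
Reactants: 15 (2E)-3-methylpent-2-en-4-yn-1-ol
Product: 16 (2E)-3-methylpenta-2,4-dien-1-ol
Conditions: H2 (1 atm, stopped at 1.0 equiv uptake), Lindlar catalyst (Pd on CaCO3 poisoned with Pb(OAc)2), quinoline, Et2O, 0 °C
Reagents that add atoms: none
Why: Lindlar semihydrogenation stops a terminal alkyne at the vinyl stage and leaves unchanged the E-trisubstituted alkene already present in commercial 15 (the future C3=C4).

Step 5
Reactants: 16 (2E)-3-methylpenta-2,4-dien-1-ol; 14 (2Z,5E)-2-(iodomethylidene)-6-methyldeca-5,9-dien-1-yl acetate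
Product: 18 (2E,6Z,10E)-7-(acetoxymethyl)-3,11-dimethylpentadeca-2,6,10,14-tetraen-1-ol, via bis-boryl adduct 17 (not isolated)
Conditions: (a) 16 (1.3 equiv), 9-BBN-H (2.1 equiv per 16), THF, 0 °C to rt; (b) degassed H2O; (c) 14, Pd(dppf)Cl2 (5 mol %), AsPh3 (10 mol %), Cs2CO3 (2 equiv), DMF–THF–H2O, rt
Reagents that add atoms: 9-borabicyclo[3.3.1]nonane (9-BBN-H), [H]B1C2CCCC1CCC2 (boron stays only in 17; 18 keeps one hydrogen from it at C5)
Why: 9-BBN-H first masks the OH as a borinate and then hydroborates only the monosubstituted end of the diene at its terminal carbon, and the B-alkyl Suzuki–Miyaura coupling joins that sp3 carbon to the vinyl iodide with retention of geometry, because oxidative addition of zerovalent palladium into C–I is much faster at rt than ionisation of the allylic acetate.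

Step 6
Reactants: 18 (2E,6Z,10E)-7-(acetoxymethyl)-3,11-dimethylpentadeca-2,6,10,14-tetraen-1-ol
Product: 19 (2E,6Z,10E)-7-(acetoxymethyl)-3,11-dimethylpentadeca-2,6,10,14-tetraenal
Conditions: activated MnO2 (excess), CH2Cl2, rt
Reagents that add atoms: none
Why: Heterogeneous MnO2 oxidation takes a primary allylic alcohol to the enal under neutral conditions without E/Z isomerisation (as for geraniol to geranial) and leaves the acetate and the other alkenes alone.

Step 7
Reactants: 19 (2E,6Z,10E)-7-(acetoxymethyl)-3,11-dimethylpentadeca-2,6,10,14-tetraenal; 20 methyl 2-(bromomethyl)prop-2-enoate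
Product: 21 methyl (2Z,6E,10Z,14E)-10-(acetoxymethyl)-2-(bromomethyl)-6,14-dimethyl-16-oxohexadeca-2,6,10,14-tetraenoate
Conditions: 20 (5 equiv), second-generation Hoveyda–Grubbs catalyst [RuCl2(H2IMes)(=CH-C6H4-2-OiPr)] (2 × 5 mol %), 1,4-benzoquinone (10 mol %), CH2Cl2, 40 °C, argon sparge
Reagents that add atoms: methyl 2-(bromomethyl)prop-2-enoate 20, C=C(CBr)C(=O)OC
Why: In this olefin cross-metathesis the ruthenium carbene engages only the single monosubstituted alkene of 19 (the trisubstituted alkenes and the enal are inert), the excess 2-substituted acrylate does not homodimerise, and, as with methacrylates, the chain ends up trans to the ester (Z descriptor), while any minor isomer converges in step 8.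

Step 8
Reactants: 21 methyl (2Z,6E,10Z,14E)-10-(acetoxymethyl)-2-(bromomethyl)-6,14-dimethyl-16-oxohexadeca-2,6,10,14-tetraenoate
Product: 25 (1S,2S,3E,7Z,11E)-19-acetoxycembra-3,7,11,15(17)-tetraen-16,2-olide (the target), via allylchromium 22 (not isolated), via silyl ether 23 (not isolated), via hydroxy ester 24 (not isolated)
Conditions: CrCl2 (20 mol %), L* (22 mol %; ligand enantiomer chosen for (1S,2S)-25), i-Pr2NEt (50 mol %), Mn powder (3 equiv), TMSCl (2 equiv), THF, rt, 21 added by syringe pump over 24 h (final 2 mM); then 1 M HCl–THF, 0 °C to rt; L* = 3,6-diphenyl-1,8-bis(4-isopropyl-4,5-dihydro-1,3-oxazol-2-yl)-9H-carbazole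
Reagents that add atoms: CrCl2, Cl[Cr]Cl (chromium and chloride stay only in 22); chlorotrimethylsilane, C[Si](C)(C)Cl (silicon stays only in 23)
Why: Proposed new method: two one-electron transfers from ligated divalent chromium turn the allylic bromide into the trivalent allylchromium 22, in which C1, the β-carbon of the enoate and normally an acceptor, becomes a donor (homoenolate, d3 equivalent) that attacks the acceptor carbon C2 of the enal through a closed Zimmerman–Traxler chair; the chain on C1 lies cis to CH2Cr (the more stable tiglate-like geometry, reached from either bromide isomer by 1,3-metal shift) and is therefore axial while the enal residue is equatorial, which gives the syn adduct and hence the cis ring fusion, and the twofold-symmetric tridentate carbazole-bisoxazoline leaves only the Re face of C2 open and so fixes (1S,2S); Mn returns chromium to the divalent state, TMSCl releases the alkoxide, and the acid work-up removes silicon and closes the lactone; the closest known reactions are the intermolecular catalytic asymmetric Nozaki–Hiyama–Kishi 2-(alkoxycarbonyl)allylation of aldehydes and the racemic CrCl2-mediated allyl bromide–aldehyde macrocyclisation used for 14-membered cembranoids, and the new element is their combination under slow addition.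

## Compound list

1 | hex-1-en-5-yne | C=CCCC#C | starting material
2 | trimethylaluminium | C[Al](C)C | starting material
3 | oxirane (ethylene oxide) | C1CO1 | starting material
4 | dimethyl[(1E)-2-methylhexa-1,5-dien-1-yl]alane | C=CCC/C(C)=C/[Al](C)C | intermediate
5 | lithium butyl(dimethyl)[(1E)-2-methylhexa-1,5-dien-1-yl]aluminate | [Li+].C=CCC/C(C)=C/[Al-](C)(C)CCCC | intermediate
6 | (3E)-4-methylocta-3,7-dien-1-ol | OCC/C=C(\C)CCC=C | intermediate
7 | (5E)-8-bromo-5-methylocta-1,5-diene | BrCC/C=C(\C)CCC=C | intermediate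
8 | prop-2-yn-1-ol (propargyl alcohol) | C#CCO | starting material
9 | acetic anhydride | CC(=O)OC(C)=O | starting material
10 | [(3E)-4-methylocta-3,7-dien-1-yl]magnesium bromide | Br[Mg]CC/C=C(\C)CCC=C | intermediate
11 | bromomagnesium prop-2-yn-1-olate | C#CCO[Mg]Br | intermediate
12 | dimagnesiated anti-adduct, vinyl MgBr on C7 cis to CH2OMgBr, drawn open | Br[Mg]/C=C(\CO[Mg]Br)CC/C=C(\C)CCC=C | intermediate
13 | bromomagnesium (2Z,5E)-2-(iodomethylidene)-6-methyldeca-5,9-dien-1-olate | I/C=C(\CO[Mg]Br)CC/C=C(\C)CCC=C | intermediate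
14 | (2Z,5E)-2-(iodomethylidene)-6-methyldeca-5,9-dien-1-yl acetate | I/C=C(\COC(C)=O)CC/C=C(\C)CCC=C | intermediate
15 | (2E)-3-methylpent-2-en-4-yn-1-ol | C#C/C(C)=C/CO | starting material
16 | (2E)-3-methylpenta-2,4-dien-1-ol | C=C/C(C)=C/CO | intermediate
17 | 9-{(3E)-5-[(9-borabicyclo[3.3.1]nonan-9-yl)oxy]-3-methylpent-3-en-1-yl}-9-borabicyclo[3.3.1]nonane | B1(CC/C(C)=C/COB2C3CCCC2CCC3)C4CCCC1CCC4 | intermediate
18 | (2E,6Z,10E)-7-(acetoxymethyl)-3,11-dimethylpentadeca-2,6,10,14-tetraen-1-ol | OC/C=C(\C)CC/C=C(\COC(C)=O)CC/C=C(\C)CCC=C | intermediate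
19 | (2E,6Z,10E)-7-(acetoxymethyl)-3,11-dimethylpentadeca-2,6,10,14-tetraenal | O=C/C=C(\C)CC/C=C(\COC(C)=O)CC/C=C(\C)CCC=C | intermediate
20 | methyl 2-(bromomethyl)prop-2-enoate | C=C(CBr)C(=O)OC | starting material
21 | methyl (2Z,6E,10Z,14E)-10-(acetoxymethyl)-2-(bromomethyl)-6,14-dimethyl-16-oxohexadeca-2,6,10,14-tetraenoate | O=C/C=C(\C)CC/C=C(\COC(C)=O)CC/C=C(\C)CC/C=C(\CBr)C(=O)OC | intermediate
22 | trivalent allylchromium from 21 (CH2Br replaced by CH2CrCl2, chiral ligand omitted) | O=C/C=C(\C)CC/C=C(\COC(C)=O)CC/C=C(\C)CC/C=C(\C[Cr](Cl)Cl)C(=O)OC | intermediate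
23 | methyl 2-[(1S,2S,3E,7Z,11E)-8-(acetoxymethyl)-4,12-dimethyl-2-(trimethylsilyloxy)cyclotetradeca-3,7,11-trien-1-yl]prop-2-enoate | C[Si](C)(C)O[C@H]1/C=C(\C)CC/C=C(\COC(C)=O)CC/C=C(\C)CC[C@H]1C(=C)C(=O)OC | intermediate
24 | methyl 2-[(1S,2S,3E,7Z,11E)-8-(acetoxymethyl)-2-hydroxy-4,12-dimethylcyclotetradeca-3,7,11-trien-1-yl]prop-2-enoate | O[C@H]1/C=C(\C)CC/C=C(\COC(C)=O)CC/C=C(\C)CC[C@H]1C(=C)C(=O)OC | intermediate
25 | (1S,2S,3E,7Z,11E)-19-acetoxycembra-3,7,11,15(17)-tetraen-16,2-olide, cis-fused α-methylene-γ-lactone | C=C1C(=O)O[C@H]2/C=C(\C)CC/C=C(\COC(C)=O)CC/C=C(\C)CC[C@@H]12 | target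

## Step count and risks

Total step count: 8.
Longest linear sequence: 7 (steps 1, 2, 3, 5, 6, 7, 8). Step 4 is the side branch.

**Step 8 (ring closure, relative and absolute configuration in one event).**
- Risks: oligomerisation, a racemic background reaction of the very reactive bromide with Mn/TMSCl, and untested facial control in a tethered transition state.
- Fallback: it sets out from 19 and comes back at 25, and it replaces the redox-generated allylchromium by an isolable allylboron donor under Brønsted-acid control. Cross-metathesis of 19 with commercial methyl 2-[(4,4,5,5-tetramethyl-1,3,2-dioxaborolan-2-yl)methyl]prop-2-enoate gives the allylboronate enal F1, which does not cyclise without a catalyst. Slow addition of it to (R)-TRIP phosphoric acid (10 mol %) in toluene at 0 °C triggers an intramolecular allylboration through the same chair (chain cis to CH2B, hence syn). The acid selects the aldehyde face, and the boron alkoxide lactonises on work-up to 25.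

**Step 7 (cross-metathesis with a 1,1-disubstituted, electron-poor allylic bromide on a polyene enal).**
- Risks: low conversion, homodimer of 19, and catalyst decay.
- Fallback: it sets out from 8 and 16 and comes back at 21. It brings C1 in as a protected alcohol and builds the bromomethyl enoate by Morita–Baylis–Hillman chemistry. Commercial tert-butyl(dimethyl)(pent-4-yn-1-yloxy)silane F2 is taken by the chemistry of step 1 to the homoallylic alcohol F3 and by that of step 2 to the bromide F4. The chemistry of step 3 (with 8 and 9) then gives the iodo acetate F5, and that of step 5 (with 16) gives the silyl ether alcohol F6. HF·pyridine gives the diol F7, and TEMPO/PhI(OAc)2 oxidises both primary alcohols to the dialdehyde F8. Methyl acrylate/DABCO reacts only at the saturated aldehyde to give the Baylis–Hillman adduct F9, and NBS/Me2S converts this with allylic shift into the Z-bromide 21.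

**Step 5 (hydroboration of an unprotected dienol and a basic aqueous palladium coupling next to a primary allylic acetate).**
- Risks: acetate hydrolysis, π-allyl side reactions, and residual borane attacking the terminal alkene of 14.
- Fallback: it sets out from 16 and 14 and comes back at 18, and it abandons the boron coupling for a base-free Negishi coupling of a preformed zinc reagent. TBSCl/imidazole turns 16 into the silyl ether F10. 9-BBN-H gives the borane F11, I2/NaOMe gives the homoallylic iodide F12, and Zn dust/LiCl gives the alkylzinc iodide F13. Pd(dppf)Cl2-catalysed coupling with 14 in THF at rt gives the coupled silyl ether F14, and HF·pyridine frees 18.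

Further compounds
F1 | step 8 | methyl (2E,6E,10Z,14E)-10-(acetoxymethyl)-6,14-dimethyl-16-oxo-2-[(4,4,5,5-tetramethyl-1,3,2-dioxaborolan-2-yl)methyl]hexadeca-2,6,10,14-tetraenoate | O=C/C=C(\C)CC/C=C(\COC(C)=O)CC/C=C(\C)CC/C=C(\CB1OC(C)(C)C(C)(C)O1)C(=O)OC
F2 | step 7 | tert-butyl(dimethyl)(pent-4-yn-1-yloxy)silane | C#CCCCO[Si](C)(C)C(C)(C)C
F3 | step 7 | (3E)-7-[tert-butyl(dimethyl)silyl]oxy-4-methylhept-3-en-1-ol | OCC/C=C(\C)CCCO[Si](C)(C)C(C)(C)C
F4 | step 7 | [(4E)-7-bromo-4-methylhept-4-en-1-yl]oxy(tert-butyl)dimethylsilane | BrCC/C=C(\C)CCCO[Si](C)(C)C(C)(C)C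
F5 | step 7 | (2Z,5E)-9-[tert-butyl(dimethyl)silyl]oxy-2-(iodomethylidene)-6-methylnon-5-en-1-yl acetate | I/C=C(\COC(C)=O)CC/C=C(\C)CCCO[Si](C)(C)C(C)(C)C
F6 | step 7 | (2E,6Z,10E)-7-(acetoxymethyl)-14-[tert-butyl(dimethyl)silyl]oxy-3,11-dimethyltetradeca-2,6,10-trien-1-ol | OC/C=C(\C)CC/C=C(\COC(C)=O)CC/C=C(\C)CCCO[Si](C)(C)C(C)(C)C
F7 | step 7 | (2E,6Z,10E)-7-(acetoxymethyl)-3,11-dimethyltetradeca-2,6,10-triene-1,14-diol | OC/C=C(\C)CC/C=C(\COC(C)=O)CC/C=C(\C)CCCO
F8 | step 7 | (2E,6Z,10E)-7-(acetoxymethyl)-3,11-dimethyltetradeca-2,6,10-trienedial | O=C/C=C(\C)CC/C=C(\COC(C)=O)CC/C=C(\C)CCC=O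
F9 | step 7 | methyl (6E,10Z,14E)-10-(acetoxymethyl)-3-hydroxy-6,14-dimethyl-2-methylidene-16-oxohexadeca-6,10,14-trienoate (racemic carbinol) | O=C/C=C(\C)CC/C=C(\COC(C)=O)CC/C=C(\C)CCC(O)C(=C)C(=O)OC
F10 | step 5 | tert-butyl(dimethyl){[(2E)-3-methylpenta-2,4-dien-1-yl]oxy}silane | C=C/C(C)=C/CO[Si](C)(C)C(C)(C)C
F11 | step 5 | 9-{(3E)-5-[tert-butyl(dimethyl)silyl]oxy-3-methylpent-3-en-1-yl}-9-borabicyclo[3.3.1]nonane | B1(CC/C(C)=C/CO[Si](C)(C)C(C)(C)C)C2CCCC1CCC2
F12 | step 5 | tert-butyl{[(2E)-5-iodo-3-methylpent-2-en-1-yl]oxy}dimethylsilane | ICC/C(C)=C/CO[Si](C)(C)C(C)(C)C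
F13 | step 5 | {(3E)-5-[tert-butyl(dimethyl)silyl]oxy-3-methylpent-3-en-1-yl}zinc iodide | I[Zn]CC/C(C)=C/CO[Si](C)(C)C(C)(C)C
F14 | step 5 | tert-butyldimethylsilyl ether of 18 | CC(C)(C)[Si](C)(C)OC/C=C(\C)CC/C=C(\COC(C)=O)CC/C=C(\C)CCC=C
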